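**Retrosynthetic overview**
- The route rests on the chroman-4-one array O1–C2–C3–C4(=O): the only stereocentre is the quaternary C2, which carries O1, a methyl group and the side chain, and whose neighbour C3 is alpha to the C4 ketone.
- The C6 phenol and the side-chain tertiary alcohol are unmasked last from a triisopropylsilyl (TIPS) and a triethylsilyl (TES) ether (12 from 11).
- The C2–C3 bond is cut: the pyranone ring, the only ring made (the benzene ring is bought), closes when a diazoketone-derived rhodium carbenoid carbon (C3) inserts into the C2–H of the (S)-secondary alkyl aryl ether 10, with retention.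
- Diazoketone 10 comes from methyl ketone 8 by deacylative diazo transfer; the O1–C2 bond and the C2 configuration come from Mitsunobu inversion of (R)-sulcatol 5 with salicyl ketone 4, followed by alkene hydration and silylation.
- Salicyl ketone 4 comes from 2-bromo-1,4-dimethoxybenzene 1 by Friedel–Crafts acetylation, demethylation and selective silylation.

Key step: step 8

Assumption: (R)-sulcatol 5 is bought in high enantiomeric purity (it is otherwise reachable by lipase resolution of racemic sulcatol); its purity sets that of the target, because C2 is never an sp2 or anionic centre after step 4.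

**Step 1**
Reactants: 1 2-bromo-1,4-dimethoxybenzene
Product: 2 1-(4-bromo-2,5-dimethoxyphenyl)ethan-1-one
Conditions: AcCl, AlCl3, CH2Cl2, 0 °C → rt; ice/aq. HCl quench
Reagents that add atoms: acetyl chloride, CC(Cl)=O
Why: Friedel–Crafts acylation should go to the ring position ortho to one methoxy group and para to bromine (the least hindered activated site), which sets the acetyl group para to Br as the C4a/C7 relation of the target requires.

**Step 2**
Reactants: 2 1-(4-bromo-2,5-dimethoxyphenyl)ethan-1-one
Product: 3 1-(4-bromo-2,5-dihydroxyphenyl)ethan-1-one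
Conditions: BBr3 (3 equiv), CH2Cl2, −78 °C → rt; then H2O
Reagents that add atoms: none
Why: Lewis-acid cleavage of aryl methyl ethers with BBr3 should remove both methyl groups and leave the aryl bromide and the ketone untouched.

**Step 3**
Reactants: 3 1-(4-bromo-2,5-dihydroxyphenyl)ethan-1-one
Product: 4 1-[4-bromo-2-hydroxy-5-(triisopropylsilyloxy)phenyl]ethan-1-one
Conditions: TIPSCl (1.05 equiv), imidazole, DMF, 0 °C → rt
Reagents that add atoms: triisopropylsilyl chloride, CC(C)[Si](Cl)(C(C)C)C(C)C
Why: Selective silylation should take the C5 hydroxyl (ortho to Br, more acidic and not hydrogen bonded), while the C2 hydroxyl is held in a hydrogen bond to the ketone and stays free for step 4.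

**Step 4**
Reactants: 4 1-[4-bromo-2-hydroxy-5-(triisopropylsilyloxy)phenyl]ethan-1-one; 5 (R)-sulcatol ((R)-6-methylhept-5-en-2-ol)
Product: 6 1-{4-bromo-2-[(2S)-6-methylhept-5-en-2-yl]oxy-5-(triisopropylsilyloxy)phenyl}ethan-1-one
Conditions: PPh3, DIAD, THF, 0 °C → rt
Reagents that add atoms: none
Why: Mitsunobu etherification of the phenol with the secondary alcohol proceeds by SN2 displacement of the activated alkoxyphosphonium, so the (R)-carbinol is inverted to the (S)-aryl ether carbon that becomes C2.

**Step 5**
Reactants: 6 1-{4-bromo-2-[(2S)-6-methylhept-5-en-2-yl]oxy-5-(triisopropylsilyloxy)phenyl}ethan-1-one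
Product: 7 1-{4-bromo-2-[(2S)-6-hydroxy-6-methylheptan-2-yl]oxy-5-(triisopropylsilyloxy)phenyl}ethan-1-one
Conditions: Co(acac)2 (20 mol %), PhSiH3, O2 (1 atm), iPrOH, rt
Reagents that add atoms: dioxygen, O=O
Why: Mukaiyama hydration (cobalt-mediated hydrogen atom transfer and oxygenation at the more substituted carbon) should add H and OH across the trisubstituted alkene in the Markovnikov sense without touching the aryl ketone, the aryl bromide or the ether stereocentre.

**Step 6**
Reactants: 7 1-{4-bromo-2-[(2S)-6-hydroxy-6-methylheptan-2-yl]oxy-5-(triisopropylsilyloxy)phenyl}ethan-1-one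
Product: 8 1-{4-bromo-2-[(2S)-6-methyl-6-(triethylsilyloxy)heptan-2-yl]oxy-5-(triisopropylsilyloxy)phenyl}ethan-1-one
Conditions: TESOTf, 2,6-lutidine, CH2Cl2, −78 → 0 °C
Reagents that add atoms: triethylsilyl trifluoromethanesulfonate, CC[Si](CC)(CC)OS(=O)(=O)C(F)(F)F
Why: Silyl triflate silylation is fast enough for a tertiary alcohol, 2,6-lutidine is too weak a base to enolise the ketone in the cold, and the TES ether prevents alkoxide chemistry in step 7 and O–H insertion in step 8.

**Step 7**
Reactants: 8 1-{4-bromo-2-[(2S)-6-methyl-6-(triethylsilyloxy)heptan-2-yl]oxy-5-(triisopropylsilyloxy)phenyl}ethan-1-one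
Product: 10 1-{4-bromo-2-[(2S)-6-methyl-6-(triethylsilyloxy)heptan-2-yl]oxy-5-(triisopropylsilyloxy)phenyl}-2-diazoethan-1-one, via trifluoroacetyl diketone 9 (not isolated)
Conditions: LiN(SiMe3)2, THF, −78 °C; CF3CO2CH2CF3; cold 1 M HCl wash; then MsN3, Et3N, H2O (1 equiv), MeCN, rt
Reagents that add atoms: methanesulfonyl azide, CS(=O)(=O)N=[N+]=[N-] (gives the N2 unit of 10); 2,2,2-trifluoroethyl trifluoroacetate, O=C(OCC(F)(F)F)C(F)(F)F (its CF3CO group stands in 9 and is lost again on the way to 10)
Why: Claisen-type trifluoroacetylation of the lithium enolate activates the methyl group, and Regitz-type detrifluoroacetylative diazo transfer from mesyl azide should then give the diazomethyl ketone, with the CF3CO group leaving as its N-sulfonyl amide and the ether stereocentre untouched.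

**Step 8**
Reactants: 10 1-{4-bromo-2-[(2S)-6-methyl-6-(triethylsilyloxy)heptan-2-yl]oxy-5-(triisopropylsilyloxy)phenyl}-2-diazoethan-1-one
Product: 11 (S)-7-bromo-2-methyl-2-[4-methyl-4-(triethylsilyloxy)pentyl]-6-(triisopropylsilyloxy)chroman-4-one
Conditions: Rh2(OAc)4 (2 mol %), CH2Cl2, rt → reflux, slow addition of 10 by syringe pump, high dilution
Reagents that add atoms: none
Why: Rh2(OAc)4, a divalent rhodium dimer, takes N2 from the diazomethyl ketone to give an electrophilic rhodium carbenoid whose carbon (future C3) inserts into the tertiary C2–H of the aryl ether through a concerted, hydride-transfer-like three-centre transition state; this is the known dirhodium-catalysed C–H insertion of ortho-alkoxyaryl diazoketones next to the ether oxygen, which gives chroman-4-ones. The pyranone ring closes as a 1,6-insertion (carbenoid C, C4, C4a, C8a, O1, C2), because the 1,5-position is the hydrogen-free ether oxygen and the aryl ketone holds the carbenoid beside the O-alkyl group. The C2–C3 bond forms on the face from which the hydrogen leaves, so the insertion goes with retention and the (S)-methine set in step 4 becomes the (S)-quaternary C2; no other stereocentre is formed. The step needs chemoselectivity for C–H insertion over attack of the O1 lone pair (oxonium ylide, then 1,2-shift or elimination to a benzofuran-3-one) and over carbene dimerisation: the O1 lone pair is delocalised into the acyl-substituted arene, the secondary alkyl group migrates poorly so ylide formation can revert, slow addition keeps the diazo concentration low, and acetate ligands give a less electrophilic carbenoid than perfluorocarboxylates would. Site selectivity follows from the substrate, since the tertiary C2–H is the only C–H that is both activated by oxygen and within reach of a six-membered closure, the side-chain oxygen is remote and silylated, and no free O–H or alkene is left.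

**Step 9**
Reactants: 11 (S)-7-bromo-2-methyl-2-[4-methyl-4-(triethylsilyloxy)pentyl]-6-(triisopropylsilyloxy)chroman-4-one
Product: 12 (S)-7-bromo-6-hydroxy-2-(4-hydroxy-4-methylpentyl)-2-methylchroman-4-one
Conditions: TBAF (3 equiv), AcOH (3 equiv), THF, 0 °C → rt
Reagents that add atoms: none
Why: Fluoride-mediated desilylation should cleave the aryl TIPS ether quickly and the tertiary TES ether more slowly, and the acetic acid buffer suppresses base-induced retro-oxa-Michael opening of the pyranone, which could erode the C2 configuration.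

**Compound list**
1 | 2-bromo-1,4-dimethoxybenzene | COc1ccc(OC)c(Br)c1 | starting material
2 | 1-(4-bromo-2,5-dimethoxyphenyl)ethan-1-one | CC(=O)c1cc(OC)c(Br)cc1OC | intermediate
3 | 1-(4-bromo-2,5-dihydroxyphenyl)ethan-1-one | CC(=O)c1cc(O)c(Br)cc1O | intermediate
4 | 1-[4-bromo-2-hydroxy-5-(triisopropylsilyloxy)phenyl]ethan-1-one | CC(=O)c1cc(O[Si](C(C)C)(C(C)C)C(C)C)c(Br)cc1O | intermediate
5 | (R)-sulcatol, (R)-6-methylhept-5-en-2-ol | CC(C)=CCC[C@@H](C)O | starting material
6 | 1-{4-bromo-2-[(2S)-6-methylhept-5-en-2-yl]oxy-5-(triisopropylsilyloxy)phenyl}ethan-1-one | CC(C)=CCC[C@H](C)Oc1cc(Br)c(O[Si](C(C)C)(C(C)C)C(C)C)cc1C(C)=O | intermediate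
7 | 1-{4-bromo-2-[(2S)-6-hydroxy-6-methylheptan-2-yl]oxy-5-(triisopropylsilyloxy)phenyl}ethan-1-one | CC(C)(O)CCC[C@H](C)Oc1cc(Br)c(O[Si](C(C)C)(C(C)C)C(C)C)cc1C(C)=O | intermediate
8 | 1-{4-bromo-2-[(2S)-6-methyl-6-(triethylsilyloxy)heptan-2-yl]oxy-5-(triisopropylsilyloxy)phenyl}ethan-1-one | CC(C)(O[Si](CC)(CC)CC)CCC[C@H](C)Oc1cc(Br)c(O[Si](C(C)C)(C(C)C)C(C)C)cc1C(C)=O | intermediate
9 | 1-{4-bromo-2-[(2S)-6-methyl-6-(triethylsilyloxy)heptan-2-yl]oxy-5-(triisopropylsilyloxy)phenyl}-4,4,4-trifluorobutane-1,3-dione (trifluoroacetyl diketone, not isolated) | CC(C)(O[Si](CC)(CC)CC)CCC[C@H](C)Oc1cc(Br)c(O[Si](C(C)C)(C(C)C)C(C)C)cc1C(=O)CC(=O)C(F)(F)F | intermediate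
10 | 1-{4-bromo-2-[(2S)-6-methyl-6-(triethylsilyloxy)heptan-2-yl]oxy-5-(triisopropylsilyloxy)phenyl}-2-diazoethan-1-one (diazoketone) | CC(C)(O[Si](CC)(CC)CC)CCC[C@H](C)Oc1cc(Br)c(O[Si](C(C)C)(C(C)C)C(C)C)cc1C(=O)C=[N+]=[N-] | intermediate
11 | (S)-7-bromo-2-methyl-2-[4-methyl-4-(triethylsilyloxy)pentyl]-6-(triisopropylsilyloxy)chroman-4-one | CC(C)(O[Si](CC)(CC)CC)CCC[C@@]1(C)CC(=O)c2cc(O[Si](C(C)C)(C(C)C)C(C)C)c(Br)cc2O1 | intermediate
12 | (S)-7-bromo-6-hydroxy-2-(4-hydroxy-4-methylpentyl)-2-methylchroman-4-one | CC(C)(O)CCC[C@@]1(C)CC(=O)c2cc(O)c(Br)cc2O1 | target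

**Step count**
Total: 9 steps. Longest linear sequence: 9 steps (1 to 12); (R)-sulcatol 5 enters at step 4.

**Steps most likely to fail**

Step 8 (carbenoid C–H insertion). The carbenoid may be captured by the O1 lone pair, and the resulting oxonium ylide may undergo a 1,2-shift or lose the side chain by elimination. Hydride abstraction without C–C bond formation and carbene dimerisation may also compete, so that insertion is not the main pathway. The fallback gives up the carbenoid closure and builds the pyranone ring by Kabbe condensation, setting out from salicyl ketone 4. Commercial sulcatone (6-methylhept-5-en-2-one) is hydrated with aqueous H2SO4 to 6-hydroxy-6-methylheptan-2-one F1. Heating 4 and F1 with pyrrolidine in toluene at 80 °C (aldol condensation, then oxa-Michael closure) should give racemic 7-bromo-2-(4-hydroxy-4-methylpentyl)-2-methyl-6-(triisopropylsilyloxy)chroman-4-one F2. Preparative chiral SFC should separate the enantiomers and give (S)-7-bromo-2-(4-hydroxy-4-methylpentyl)-2-methyl-6-(triisopropylsilyloxy)chroman-4-one F3, its configuration being assigned by anomalous-dispersion X-ray analysis of the bromide. Buffered TBAF/AcOH in THF then removes the TIPS group, and the sequence comes back to the route at 12.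

Step 4 (Mitsunobu etherification). The hydrogen-bonded ortho-acyl phenol may react slowly, so that elimination of the activated alcohol or alkylation of the reduced azodicarboxylate takes over. The fallback replaces the redox condensation by a sulfonate displacement, setting out from 5 and 4. MsCl and Et3N in CH2Cl2 at 0 °C convert 5, with retention, into (R)-6-methylhept-5-en-2-yl methanesulfonate F4. F4 is then displaced by the phenoxide of 4 (K2CO3, DMF, 50 °C) in an SN2 reaction with inversion, and the sequence comes back to the route at 6.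

Step 7 (trifluoroacetylation and diazo transfer). C-acylation of the enolate may be incomplete, or diketone 9 may revert to 8 by retro-Claisen cleavage before the diazo group is transferred. The fallback installs the diazo group through an alpha-bromoketone, setting out from 8. LiN(SiMe3)2 and TMSCl in THF at −78 °C should give 1-{4-bromo-2-[(2S)-6-methyl-6-(triethylsilyloxy)heptan-2-yl]oxy-5-(triisopropylsilyloxy)phenyl}-1-(trimethylsilyloxy)ethene F5. NBS in THF at 0 °C converts it into 2-bromo-1-{4-bromo-2-[(2S)-6-methyl-6-(triethylsilyloxy)heptan-2-yl]oxy-5-(triisopropylsilyloxy)phenyl}ethan-1-one F6. N,N'-ditosylhydrazine and DBU in THF at 0 °C (N-alkylation, then double loss of sulfinate) then give the diazoketone, and the sequence comes back to the route at 10.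

**Further compounds**
F1 | step 8 | 6-hydroxy-6-methylheptan-2-one | CC(=O)CCCC(C)(C)O
F2 | step 8 | racemic 7-bromo-2-(4-hydroxy-4-methylpentyl)-2-methyl-6-(triisopropylsilyloxy)chroman-4-one | CC(C)(O)CCCC1(C)CC(=O)c2cc(O[Si](C(C)C)(C(C)C)C(C)C)c(Br)cc2O1
F3 | step 8 | (S)-7-bromo-2-(4-hydroxy-4-methylpentyl)-2-methyl-6-(triisopropylsilyloxy)chroman-4-one | CC(C)(O)CCC[C@@]1(C)CC(=O)c2cc(O[Si](C(C)C)(C(C)C)C(C)C)c(Br)cc2O1
F4 | step 4 | (R)-6-methylhept-5-en-2-yl methanesulfonate | CC(C)=CCC[C@@H](C)OS(C)(=O)=O
F5 | step 7 | 1-{4-bromo-2-[(2S)-6-methyl-6-(triethylsilyloxy)heptan-2-yl]oxy-5-(triisopropylsilyloxy)phenyl}-1-(trimethylsilyloxy)ethene | CC(C)(O[Si](CC)(CC)CC)CCC[C@H](C)Oc1cc(Br)c(O[Si](C(C)C)(C(C)C)C(C)C)cc1C(=C)O[Si](C)(C)C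
F6 | step 7 | 2-bromo-1-{4-bromo-2-[(2S)-6-methyl-6-(triethylsilyloxy)heptan-2-yl]oxy-5-(triisopropylsilyloxy)phenyl}ethan-1-one | CC(C)(O[Si](CC)(CC)CC)CCC[C@H](C)Oc1cc(Br)c(O[Si](C(C)C)(C(C)C)C(C)C)cc1C(=O)CBr
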